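# Design of a total synthesis of mururin C by furan-based electrocyclization

## The problem

Mururin C (24) is a flat, fully aromatic 2-arylbenzofuran. The furan ring carries ring B (3,4-dihydroxy-5-methoxyphenyl) at C2 and a formyl group at C3; the fused benzene ring A carries a 3-hydroxypropyl chain at C5 and a methoxy group at C7. There is no stereogenic centre and no stereogenic double bond, so nothing has to relay stereochemical information. The task is to place four different substituents on the bicycle and three different oxygen functions on ring B without ambiguity. The ring B catechol is oxidised easily in base and air, the C3 aldehyde does not tolerate hydride, hydrogenation or organometallic reagents, and the primary alcohol would react with the electrophile that introduces the aldehyde. All three hydroxyl groups must therefore stay masked through the carbon–carbon bond formations and be released last without cleaving either aryl methyl ether. C2 and C3 are adjacent and are best functionalised in that order, because C2–H is the acidic position of a benzofuran and a 2-aryl group then directs an electrophile to C3. The feature that allows a less obvious construction is ring A itself: it shares the C3a=C7a bond with the furan and has oxygen on C7, the chain on C5 and hydrogen on C4 and C6. Read from the furan, C7a–C7(O)=C6 is a 1-oxyvinyl group on the alpha carbon and C3a–C4=C5–chain is an (E)-alkenyl group on the beta carbon, so ring A is a hexatriene whose central double bond is the furan C2=C3 bond and whose termini are C6 and C5. Furan gives up little aromatic stabilisation, so such a triene can close thermally, and the one stereocentre that appears on the way (C5 of the cycloadduct) disappears on aromatisation.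

## Retrosynthesis

**Release of the hydroxyl groups (24 from 23).** Only the three O–benzyl bonds are cut. Benzyl is used for all three hydroxyls because it survives n-BuLi, palladium catalysis and POCl3/DMF, which silyl ethers or acetals would not all do. Removal is planned with BCl3 and a cation scavenger rather than hydrogen, because the C3 aldehyde is present. The forward step must cleave two aryl and one alkyl benzyl ether and leave two aryl methyl ethers and the aldehyde untouched.

**C3–CHO bond (23 from 21).** Removing the formyl carbon gives 2-arylbenzofuran 21. The neighbouring option, carrying a C3 carbon substituent through the cross-coupling, would place an electrophilic group next to the carbon that has to be metalated. In 21, C3 is the beta carbon of an aryl enol ether, so a Vilsmeier–Haack reaction should find it. The forward step must prefer C3 over the alkoxy-activated positions of rings A and B.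

**C2–C1' bond (21 from 14 and 18).** This cut divides the molecule into two fragments of similar size and uses the innate acidity of C2–H in benzofuran 14 (lithiation, zincation, Negishi coupling with bromide 18). It is preferred to forming the furan ring at this stage, because ring A is to be grown onto an existing furan.

**Ring B fragment (18 from 17 from 15).** The two O–benzyl bonds of 18 lead back to catechol 17, and one catechol oxygen is traced to the formyl group of the commercial salicylaldehyde 15 (Dakin oxidation). Compound 15 already has bromine, methoxy and hydroxyl in the required positions. This avoids a selective mono-demethylation of a symmetrical dimethoxyphenol.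

**Ether exchange (14 from 12).** The C7 oxygen is delivered by the ring-forming step as a silyl ether. Fluoride and iodomethane convert it to the methyl ether in one operation through phenoxide 13.

**Ring A, the key cut (12 from 9).** The C5–C6 bond is cut and two hydrogens are added back, which opens ring A to the 2-(1-siloxyvinyl)-3-[(E)-alkenyl]furan 9.
- Against a benzene-based approach, the positions of the two alkenyl groups on the furan fix the C7 oxygen and the C5 chain with no regiochemical choice, and the chain arrives complete.
- The precursor has one ring fewer and is assembled from three small pieces.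
- The forward reaction must achieve disrotatory closure to cycloadduct 10, hydrogen shift to 11 and dehydrogenation to 12 without loss of the enol ether.

**Triene assembly (9 from 8; 8 from 7 and 4; 7 from 5; 4 from 3 from 1).**
- The Si–O bond of 9 leads to methyl ketone 8, which has a single enolisable site.
- The furan C3–alkenyl bond of 8 is cut to bromoketone 7 and (E)-alkenylboronate 4 (Suzuki–Miyaura coupling); the acyl group activates the C–Br bond.
- Ketone 7 comes from 3-bromofuran 5 through lithio species 6.
- Boronate 4 comes from benzyl ether 3 and thus from pent-4-yn-1-ol 1; the hydroboration sets the E geometry.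

## Roads not taken

**Alternative 1:** The C2–C1' and C3–CH bonds are cut together. The 2-lithio derivative of benzofuran A2 (the silyl-protected analogue of 14) would add to ring B pinacol boronate A3. Dimethoxycarbenium tetrafluoroborate would then attack C3 of the ate complex, forming the C3–CH(OMe)2 bond while ring B migrates from boron to C2, to give the 2-boryl-2,3-dihydrobenzofuran A1.
- Merits: it is a three-component union; the formyl carbon arrives at the correct oxidation level as an acetal; the site of carbon–carbon bond formation at C3 is dictated by the mechanism, not by competition between electron-rich rings.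
- Weak points: A1 is not aromatic and holds two stereocentres that must be destroyed again. The electrophile leaves no leaving group on C3, so the furan can only be regenerated by oxidising the hindered tertiary C2–B bond and dehydrating, which is at least one more operation. The carbenium salt is also a methylating agent and may simply quench the ate complex, and this electrophile has no close precedent with benzofuranyl boronate complexes. No ring is formed, so A2 must still be supplied with ring A in place.
- Comparison: this road would replace only steps 10 and 11 of the chosen route, with no saving in step count. It is better in regiochemical certainty at C3. The chosen plan sets against that the strong innate C3 preference of 2-arylbenzofurans in Vilsmeier–Haack reactions, two textbook operations, and a ring A construction that Alternative 1 does not address.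

**Alternative 2:** The O1–C2 and C3–CH2 bonds are cut, so the furan ring is the one that closes. PtCl2 (divalent platinum) would activate the diarylalkyne A5, whose phenol is protected as a MOM ether. The ether oxygen attacks the alkyne, and the methoxymethyl group moves from oxygen to C3 to give 3-(methoxymethyl)benzofuran A4.
- Merits: one catalytic, atom-economical step forms the heterocycle, fixes ring B at C2 and installs the C3 carbon with complete regiocontrol. Ring A is taken from an inexpensive guaiacol-type arene, and the assembly by Sonogashira coupling is convergent.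
- Weak points: the C3 carbon arrives as a methyl ether and must be oxidised to the aldehyde in a molecule holding three other benzylic ethers. Protodemetalation of the vinylplatinum intermediate would give the 3-unsubstituted benzofuran. A5 needs an ortho-iodinated tetrasubstituted phenol.
- Comparison: in step count this road is at least as short as the chosen one, and its ring-forming step is catalytic and mild; on both counts it is the better road. The chosen plan sets against it that the formyl group is introduced directly as an aldehyde with no late chemoselective oxidation, and that the ring A substitution pattern is built from the furan instead of relying on halogenation of a phenol.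

**Alternative 3:** The C7–C7a bond is cut. Stobbe half-ester A7 would be heated with Ac2O and NaOAc; the mixed anhydride acylates the furan alpha carbon, and the ring aromatises as ethyl 7-acetoxybenzofuran-5-carboxylate A6.
- Merits: classical ionic chemistry, cheap reagents, no high dilution, and cyclisation onto the most nucleophilic furan position. As a ring closure it is more reliable than a thermal pericyclic reaction.
- Weak points: A6 carries a one-carbon ester at C5 where the target needs a three-carbon alcohol. Reduction, oxidation, two-carbon olefination, hydrogenation and a second reduction are needed, plus exchange of acetate for methyl ether, before the same endgame can begin.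
- Comparison: the ring-forming step is safer than the chosen one, which is a real advantage. The chosen plan sets against it that the whole chain enters with the alkyne at the correct oxidation level, so it reaches the stage of 14 in about two fewer operations.

Key step: step 6

## Route

Remark on the chemistry: the hydrogen shift that restores the furan after ring closure in step 6 is drawn as giving the 4,5-dihydro isomer 11; dehydrogenation leads to arene 12 whichever hydrogen migrates.

Step 1
Reactants: 1 pent-4-yn-1-ol
Product: 3 benzyl pent-4-yn-1-yl ether, via sodium alkoxide 2 (not isolated)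
Conditions: NaH, BnBr, n-Bu4NI (cat.), THF, 0 °C → rt
Reagents that add atoms: benzyl bromide, BrCc1ccccc1
Why: Williamson ether synthesis; NaH removes only the hydroxyl proton (far more acidic than the alkyne C–H) and alkoxide 2 displaces bromide from benzyl bromide by SN2, with iodide catalysis.

Step 2
Reactants: 3 benzyl pent-4-yn-1-yl ether
Product: 4 2-[(E)-5-(benzyloxy)pent-1-en-1-yl]-4,4,5,5-tetramethyl-1,3,2-dioxaborolane
Conditions: pinacolborane, Cp2Zr(H)Cl (5 mol %), Et3N (10 mol %), neat, 60 °C
Reagents that add atoms: pinacolborane, CC1(C)OBOC1(C)C
Why: Zirconium-catalysed hydroboration of a terminal alkyne; syn addition with boron at the terminal carbon should give the (E)-alkenylboronate only, and the benzyl ether is inert.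

Step 3
Reactants: 5 3-bromofuran
Product: 7 1-(3-bromofuran-2-yl)ethanone, via 3-bromo-2-lithiofuran 6 (not isolated)
Conditions: LiN(i-Pr)2, THF, −78 °C; then N-methoxy-N-methylacetamide, −78 → 0 °C; aq NH4Cl
Reagents that add atoms: N-methoxy-N-methylacetamide, CON(C)C(C)=O
Why: Directed deprotonation; the C2–H flanked by ring oxygen and bromine is removed by the amide base at −78 °C without bromine–lithium exchange, and acylation with the N-methoxy-N-methylamide stops at the ketone because the chelated adduct collapses only on work-up.

Step 4
Reactants: 7 1-(3-bromofuran-2-yl)ethanone; 4 2-[(E)-5-(benzyloxy)pent-1-en-1-yl]-4,4,5,5-tetramethyl-1,3,2-dioxaborolane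
Product: 8 1-{3-[(E)-5-(benzyloxy)pent-1-en-1-yl]furan-2-yl}ethanone
Conditions: PdCl2(dppf) (3 mol %), K3PO4, 1,4-dioxane/H2O, 80 °C
Reagents that add atoms: none
Why: Suzuki–Miyaura coupling; the ortho acyl group activates the C3–Br bond toward oxidative addition to zerovalent palladium, and transmetalation and reductive elimination retain the E geometry of the alkenylboronate.

Step 5
Reactants: 8 1-{3-[(E)-5-(benzyloxy)pent-1-en-1-yl]furan-2-yl}ethanone
Product: 9 tert-butyl[(1-{3-[(E)-5-(benzyloxy)pent-1-en-1-yl]furan-2-yl}ethenyl)oxy]dimethylsilane
Conditions: t-BuMe2SiOTf, Et3N, CH2Cl2, 0 °C; filtration through Et3N-deactivated silica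
Reagents that add atoms: tert-butyldimethylsilyl trifluoromethanesulfonate, CC(C)(C)[Si](C)(C)OS(=O)(=O)C(F)(F)F
Why: Enol silylation of a methyl ketone with a silyl triflate and an amine; there is only one enolisable site, and the acid-labile product is kept on base-washed supports and used promptly.

Step 6
Reactants: 9 tert-butyl[(1-{3-[(E)-5-(benzyloxy)pent-1-en-1-yl]furan-2-yl}ethenyl)oxy]dimethylsilane
Product: 12 {[5-(3-(benzyloxy)propyl)benzofuran-7-yl]oxy}(tert-butyl)dimethylsilane, via electrocyclization adduct 10 (not isolated), via dihydrobenzofuran silyl enol ether 11 (not isolated)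
Conditions: 1,2-dichlorobenzene (degassed, 0.02 M, base-washed glassware), 160 °C; cool; then DDQ (1.1 equiv), rt
Reagents that add atoms: none
Why: The furan C2=C3 bond of 9 is the ring-locked cis central double bond of a hexatriene whose termini are the enol ether CH2 and the alkene carbon bearing the chain; on heating, an orbital-symmetry-allowed disrotatory 6π-electrocyclization joins these termini (C5–C6) and closes the six-membered carbocycle, ring A, as cycloadduct 10. The closure costs only the modest aromatic stabilisation of furan, and a suprafacial 1,5-hydrogen shift then restores the furan to give 11. The single stereocentre formed (C5 of 10 and 11) is racemic and is erased on aromatisation, so nothing has to control it. After cooling, DDQ abstracts hydride from the allylic, furan-activated position of 11 and loss of a proton gives arene 12, with oxygen at C7 and the chain at C5 as fixed by the positions of the two alkenyl groups on the furan. The closest known reaction type is the thermal electrocyclization–dehydrogenation of 2,3-dialkenyl heteroarenes (carbazoles from 2,3-divinylindoles, benzofurans from 2,3-dialkenylfurans). The selectivity needed is ring closure over enol ether cleavage, oligomerisation and a 1,7-hydrogen shift; high dilution, acid-free degassed solvent and the E geometry, which keeps the allylic CH2 away from the enol ether terminus, should secure it. Adding DDQ only after closure and at room temperature keeps the oxidant away from the silyl enol ether of 9 and spares the benzyl ether and the benzylic CH2 of the chain.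

Step 7
Reactants: 12 {[5-(3-(benzyloxy)propyl)benzofuran-7-yl]oxy}(tert-butyl)dimethylsilane
Product: 14 5-[3-(benzyloxy)propyl]-7-methoxybenzofuran, via cesium benzofuran-7-olate 13 (not isolated)
Conditions: CsF, MeI, DMF, rt
Reagents that add atoms: iodomethane, CI
Why: One-pot desilylation–alkylation; fluoride cleaves the aryl O–Si bond and cesium phenoxide 13 is methylated in the flask by iodomethane (SN2), while the alkyl benzyl ether is untouched.

Step 8
Reactants: 15 5-bromo-2-hydroxy-3-methoxybenzaldehyde
Product: 17 5-bromo-3-methoxybenzene-1,2-diol, via aryl formate 16 (not isolated)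
Conditions: 30% aq H2O2, NaOH, H2O, 0 °C → rt; then aq HCl
Reagents that add atoms: hydrogen peroxide, OO
Why: Dakin oxidation; hydroperoxide adds to the aldehyde of the ortho-hydroxybenzaldehyde, aryl migration gives formate 16, and the basic medium saponifies it to the catechol.

Step 9
Reactants: 17 5-bromo-3-methoxybenzene-1,2-diol
Product: 18 1,2-bis(benzyloxy)-5-bromo-3-methoxybenzene
Conditions: BnBr, K2CO3, DMF, 60 °C (N2)
Reagents that add atoms: benzyl bromide, BrCc1ccccc1
Why: Double Williamson O-benzylation of the catechol with carbonate base, run under inert gas on crude 17 to forestall air oxidation.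

Step 10
Reactants: 14 5-[3-(benzyloxy)propyl]-7-methoxybenzofuran; 18 1,2-bis(benzyloxy)-5-bromo-3-methoxybenzene
Product: 21 2-[3,4-bis(benzyloxy)-5-methoxyphenyl]-5-[3-(benzyloxy)propyl]-7-methoxybenzofuran, via 2-lithiobenzofuran 19 (not isolated), via 2-benzofuranylzinc chloride 20 (not isolated)
Conditions: n-BuLi, THF, −78 °C; ZnCl2, −78 °C → rt; then 18, Pd2(dba)3 (2 mol %), XPhos (8 mol %), THF, 60 °C
Reagents that add atoms: none
Why: C2–H is the most acidic site of a benzofuran and is lithiated cleanly at −78 °C; transmetalation to zinc gives 20, which undergoes Negishi coupling with the electron-rich bromide 18 on a zerovalent palladium–biarylphosphine catalyst, ethers being inert.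

Step 11
Reactants: 21 2-[3,4-bis(benzyloxy)-5-methoxyphenyl]-5-[3-(benzyloxy)propyl]-7-methoxybenzofuran
Product: 23 2-[3,4-bis(benzyloxy)-5-methoxyphenyl]-5-[3-(benzyloxy)propyl]-7-methoxybenzofuran-3-carbaldehyde, via iminium chloride 22 (not isolated)
Conditions: POCl3, DMF, 0 → 60 °C; then H2O (NaOAc buffer)
Reagents that add atoms: N,N-dimethylformamide, CN(C)C=O; water, O
Why: Vilsmeier–Haack formylation; C3 of a 2-arylbenzofuran is the beta carbon of an aryl enol ether and attack there gives a cation stabilised by O1 and ring B, so the chloroiminium ion should react at C3 in preference to the positions of rings A and B, and hydrolysis of iminium 22 gives the aldehyde.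

Step 12
Reactants: 23 2-[3,4-bis(benzyloxy)-5-methoxyphenyl]-5-[3-(benzyloxy)propyl]-7-methoxybenzofuran-3-carbaldehyde
Product: 24 mururin C, 2-(3,4-dihydroxy-5-methoxyphenyl)-5-(3-hydroxypropyl)-7-methoxybenzofuran-3-carbaldehyde
Conditions: BCl3, pentamethylbenzene, CH2Cl2, −78 → −20 °C; then MeOH, H2O
Reagents that add atoms: none
Why: Lewis-acid debenzylation; BCl3 coordinates the ether oxygens and the benzyl cations are trapped irreversibly by pentamethylbenzene (Friedel–Crafts alkylation), so all three benzyl ethers should cleave at low temperature while the aryl methyl ethers, which have no chelating ortho carbonyl, and the aldehyde, which meets no reductant, survive.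

## Compound list

1 | pent-4-yn-1-ol | C#CCCCO | starting material
2 | sodium pent-4-yn-1-olate | [Na+].[O-]CCCC#C | intermediate (not isolated)
3 | benzyl pent-4-yn-1-yl ether | C#CCCCOCc1ccccc1 | intermediate
4 | 2-[(E)-5-(benzyloxy)pent-1-en-1-yl]-4,4,5,5-tetramethyl-1,3,2-dioxaborolane | CC1(C)OB(/C=C/CCCOCc2ccccc2)OC1(C)C | intermediate
5 | 3-bromofuran | Brc1ccoc1 | starting material
6 | 3-bromo-2-lithiofuran | [Li]c1occc1Br | intermediate (not isolated)
7 | 1-(3-bromofuran-2-yl)ethanone | CC(=O)c1occc1Br | intermediate
8 | 1-{3-[(E)-5-(benzyloxy)pent-1-en-1-yl]furan-2-yl}ethanone | CC(=O)c1occc1/C=C/CCCOCc1ccccc1 | intermediate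
9 | tert-butyl[(1-{3-[(E)-5-(benzyloxy)pent-1-en-1-yl]furan-2-yl}ethenyl)oxy]dimethylsilane | C=C(O[Si](C)(C)C(C)(C)C)c1occc1/C=C/CCCOCc1ccccc1 | intermediate
10 | {[5-(3-(benzyloxy)propyl)-5,6-dihydrobenzofuran-7-yl]oxy}(tert-butyl)dimethylsilane (racemic at C5) | CC(C)(C)[Si](C)(C)OC1=C2OC=CC2=CC(CCCOCc2ccccc2)C1 | intermediate (not isolated)
11 | {[5-(3-(benzyloxy)propyl)-4,5-dihydrobenzofuran-7-yl]oxy}(tert-butyl)dimethylsilane (racemic at C5) | CC(C)(C)[Si](C)(C)OC1=CC(CCCOCc2ccccc2)Cc2ccoc21 | intermediate (not isolated)
12 | {[5-(3-(benzyloxy)propyl)benzofuran-7-yl]oxy}(tert-butyl)dimethylsilane | CC(C)(C)[Si](C)(C)Oc1cc(CCCOCc2ccccc2)cc2ccoc12 | intermediate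
13 | cesium 5-[3-(benzyloxy)propyl]benzofuran-7-olate | [Cs+].[O-]c1cc(CCCOCc2ccccc2)cc2ccoc12 | intermediate (not isolated)
14 | 5-[3-(benzyloxy)propyl]-7-methoxybenzofuran | COc1cc(CCCOCc2ccccc2)cc2ccoc12 | intermediate
15 | 5-bromo-2-hydroxy-3-methoxybenzaldehyde | COc1cc(Br)cc(C=O)c1O | starting material
16 | 5-bromo-2-hydroxy-3-methoxyphenyl formate | COc1cc(Br)cc(OC=O)c1O | intermediate (not isolated)
17 | 5-bromo-3-methoxybenzene-1,2-diol | COc1cc(Br)cc(O)c1O | intermediate
18 | 1,2-bis(benzyloxy)-5-bromo-3-methoxybenzene | COc1cc(Br)cc(OCc2ccccc2)c1OCc1ccccc1 | intermediate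
19 | {5-[3-(benzyloxy)propyl]-7-methoxybenzofuran-2-yl}lithium | [Li]c1cc2cc(CCCOCc3ccccc3)cc(OC)c2o1 | intermediate (not isolated)
20 | {5-[3-(benzyloxy)propyl]-7-methoxybenzofuran-2-yl}zinc chloride | Cl[Zn]c1cc2cc(CCCOCc3ccccc3)cc(OC)c2o1 | intermediate (not isolated)
21 | 2-[3,4-bis(benzyloxy)-5-methoxyphenyl]-5-[3-(benzyloxy)propyl]-7-methoxybenzofuran | COc1cc(-c2cc3cc(CCCOCc4ccccc4)cc(OC)c3o2)cc(OCc2ccccc2)c1OCc1ccccc1 | intermediate
22 | N-({2-[3,4-bis(benzyloxy)-5-methoxyphenyl]-5-[3-(benzyloxy)propyl]-7-methoxybenzofuran-3-yl}methylidene)-N-methylmethanaminium chloride | C[N+](C)=Cc1c(-c2cc(OC)c(OCc3ccccc3)c(OCc3ccccc3)c2)oc2c(OC)cc(CCCOCc3ccccc3)cc12.[Cl-] | intermediate (not isolated)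
23 | 2-[3,4-bis(benzyloxy)-5-methoxyphenyl]-5-[3-(benzyloxy)propyl]-7-methoxybenzofuran-3-carbaldehyde | COc1cc(-c2oc3c(OC)cc(CCCOCc4ccccc4)cc3c2C=O)cc(OCc2ccccc2)c1OCc1ccccc1 | intermediate
24 | mururin C, 2-(3,4-dihydroxy-5-methoxyphenyl)-5-(3-hydroxypropyl)-7-methoxybenzofuran-3-carbaldehyde | COc1cc(-c2oc3c(OC)cc(CCCO)cc3c2C=O)cc(O)c1O | target

## Step count and risk

Total: 12 steps. Longest linear sequence: 9 steps (steps 1, 2, 4, 5, 6, 7, 10, 11, 12, from pent-4-yn-1-ol).

**Step 6 (key step).**
- What may go wrong: the cycloadduct may revert to the aromatic triene faster than the hydrogen shift occurs at temperatures the enol ether tolerates, so ring closure stays incomplete. Trace acid may cleave the silyl enol ether back to ketone 8. The electron-rich triene may oligomerise. Any triene left when DDQ is added will be consumed by the oxidant.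
- Harmless outcome: loss of the silyl group during oxidation does no damage, because such material is methylated in step 7 through the same phenoxide 13.
- Fallback: ring A is taken from a benzene instead of being built. Aldehyde 15 is O-alkylated with ethyl bromoacetate and K2CO3 in DMF at 100 °C, with aldol condensation in the flask, to give ethyl 5-bromo-7-methoxybenzofuran-2-carboxylate F1. Saponification (NaOH, aqueous EtOH, then HCl) gives 5-bromo-7-methoxybenzofuran-2-carboxylic acid F2, and decarboxylation with Cu powder in quinoline at 200 °C gives 5-bromo-7-methoxybenzofuran F3. A B-alkyl Suzuki–Miyaura coupling of F3 with 9-[3-(benzyloxy)propyl]-9-borabicyclo[3.3.1]nonane F4 (made in the flask from allyl benzyl ether and 9-borabicyclo[3.3.1]nonane), using PdCl2(dppf) and K3PO4, returns to the route at 14.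

**Step 11.**
- What may go wrong: formylation may go to an alkoxy-activated carbon of ring B or ring A instead of C3, or the reaction at the hindered C3 may be sluggish, and forcing it may cause acid-mediated loss of benzyl groups.
- Fallback: halogenation–metalation replaces direct formylation. Compound 21 is brominated with N-bromosuccinimide in MeCN at 0 °C to 2-[3,4-bis(benzyloxy)-5-methoxyphenyl]-5-[3-(benzyloxy)propyl]-3-bromo-7-methoxybenzofuran F5. Bromine–lithium exchange with n-BuLi in THF at −78 °C gives the 3-lithio derivative {2-[3,4-bis(benzyloxy)-5-methoxyphenyl]-5-[3-(benzyloxy)propyl]-7-methoxybenzofuran-3-yl}lithium F6, and quenching with DMF returns to the route at 23.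

**Step 12.**
- What may go wrong: the alkyl benzyl ether may cleave more slowly than the aryl ones. Warming to complete it may cause demethylation next to the boron-bound catechol or Lewis-acid attack at the aldehyde.
- Fallback: the protecting groups are exchanged before the aldehyde exists.
  - Compound 21 is hydrogenolysed (H2, 10% Pd/C, EtOAc/MeOH) to 5-[5-(3-hydroxypropyl)-7-methoxybenzofuran-2-yl]-3-methoxybenzene-1,2-diol F7.
  - Acetylation (Ac2O, pyridine) gives 3-[2-(3,4-diacetoxy-5-methoxyphenyl)-7-methoxybenzofuran-5-yl]propyl acetate F8.
  - Vilsmeier–Haack formylation (POCl3, DMF, then water) proceeds through the iminium chloride N-({2-(3,4-diacetoxy-5-methoxyphenyl)-5-(3-acetoxypropyl)-7-methoxybenzofuran-3-yl}methylidene)-N-methylmethanaminium chloride F9 to 3-[2-(3,4-diacetoxy-5-methoxyphenyl)-3-formyl-7-methoxybenzofuran-5-yl]propyl acetate F10.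
  - Methanolysis (K2CO3, degassed MeOH, 0 °C, then dilute HCl) returns to the route at 24.

**Step 10.**
- What may go wrong: oxidative addition to the electron-rich bromide may be slow, so that protonation or homocoupling of the zinc reagent competes. Lithiation may be incomplete, or deprotonation at a benzylic ether position may compete.
- Fallback: no organometallic reagent is made. Compounds 14 and 18 are joined by direct C2–H arylation (Pd(OAc)2, PCy3·HBF4, pivalic acid, K2CO3, DMA, 100 °C; concerted metalation–deprotonation), which returns to the route at 21 without any new compound.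

## Further compounds

F1 | step 6 | ethyl 5-bromo-7-methoxybenzofuran-2-carboxylate | CCOC(=O)c1cc2cc(Br)cc(OC)c2o1
F2 | step 6 | 5-bromo-7-methoxybenzofuran-2-carboxylic acid | OC(=O)c1cc2cc(Br)cc(OC)c2o1
F3 | step 6 | 5-bromo-7-methoxybenzofuran | COc1cc(Br)cc2ccoc12
F4 | step 6 | 9-[3-(benzyloxy)propyl]-9-borabicyclo[3.3.1]nonane | C1CCC2CCCC1B2CCCOCc1ccccc1
F5 | step 11 | 2-[3,4-bis(benzyloxy)-5-methoxyphenyl]-5-[3-(benzyloxy)propyl]-3-bromo-7-methoxybenzofuran | COc1cc(-c2oc3c(OC)cc(CCCOCc4ccccc4)cc3c2Br)cc(OCc2ccccc2)c1OCc1ccccc1
F6 | step 11 | {2-[3,4-bis(benzyloxy)-5-methoxyphenyl]-5-[3-(benzyloxy)propyl]-7-methoxybenzofuran-3-yl}lithium | COc1cc(-c2oc3c(OC)cc(CCCOCc4ccccc4)cc3c2[Li])cc(OCc2ccccc2)c1OCc1ccccc1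
F7 | step 12 | 5-[5-(3-hydroxypropyl)-7-methoxybenzofuran-2-yl]-3-methoxybenzene-1,2-diol | COc1cc(-c2cc3cc(CCCO)cc(OC)c3o2)cc(O)c1O
F8 | step 12 | 3-[2-(3,4-diacetoxy-5-methoxyphenyl)-7-methoxybenzofuran-5-yl]propyl acetate | COc1cc(-c2cc3cc(CCCOC(C)=O)cc(OC)c3o2)cc(OC(C)=O)c1OC(C)=O
F9 | step 12 | N-({2-(3,4-diacetoxy-5-methoxyphenyl)-5-(3-acetoxypropyl)-7-methoxybenzofuran-3-yl}methylidene)-N-methylmethanaminium chloride | C[N+](C)=Cc1c(-c2cc(OC)c(OC(C)=O)c(OC(C)=O)c2)oc2c(OC)cc(CCCOC(C)=O)cc12.[Cl-]
F10 | step 12 | 3-[2-(3,4-diacetoxy-5-methoxyphenyl)-3-formyl-7-methoxybenzofuran-5-yl]propyl acetate | COc1cc(-c2oc3c(OC)cc(CCCOC(C)=O)cc3c2C=O)cc(OC(C)=O)c1OC(C)=O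
F0 | step 10 | none | none
A1 | alternative 1 | 2-[3,4-bis(benzyloxy)-5-methoxyphenyl]-3-(dimethoxymethyl)-7-methoxy-2-(pinacolboryl)-5-[3-(tert-butyldimethylsilyloxy)propyl]-2,3-dihydrobenzofuran (racemic, aryl and acetal trans, one enantiomer drawn) | COC(OC)[C@@H]1c2cc(CCCO[Si](C)(C)C(C)(C)C)cc(OC)c2O[C@@]1(B1OC(C)(C)C(C)(C)O1)c1cc(OC)c(OCc2ccccc2)c(OCc2ccccc2)c1
A2 | alternative 1 | tert-butyl[3-(7-methoxybenzofuran-5-yl)propoxy]dimethylsilane | COc1cc(CCCO[Si](C)(C)C(C)(C)C)cc2ccoc12
A3 | alternative 1 | 2-[3,4-bis(benzyloxy)-5-methoxyphenyl]-4,4,5,5-tetramethyl-1,3,2-dioxaborolane | COc1cc(B2OC(C)(C)C(C)(C)O2)cc(OCc2ccccc2)c1OCc1ccccc1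
A4 | alternative 2 | 2-[3,4-bis(benzyloxy)-5-methoxyphenyl]-5-(3-benzyloxypropyl)-7-methoxy-3-(methoxymethyl)benzofuran | COCc1c(-c2cc(OC)c(OCc3ccccc3)c(OCc3ccccc3)c2)oc2c(OC)cc(CCCOCc3ccccc3)cc12
A5 | alternative 2 | 1-{[3,4-bis(benzyloxy)-5-methoxyphenyl]ethynyl}-5-[3-(benzyloxy)propyl]-3-methoxy-2-(methoxymethoxy)benzene | COCOc1c(OC)cc(CCCOCc2ccccc2)cc1C#Cc1cc(OC)c(OCc2ccccc2)c(OCc2ccccc2)c1
A6 | alternative 3 | ethyl 7-acetoxybenzofuran-5-carboxylate | CCOC(=O)c1cc(OC(C)=O)c2occc2c1
A7 | alternative 3 | (E)-3-(ethoxycarbonyl)-4-(furan-3-yl)but-3-enoic acid | CCOC(=O)/C(CC(=O)O)=C/c1ccoc1
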